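**Retrosynthetic overview**
1. The last bond is C5'(ring B)–CH, which sets the only stereocentre. Caraganin A ⇒ cajanin + a vinylogous para-quinone methide, released from a racemic 1,3-diarylallyl alcohol under a chiral phosphoric acid.
2. The key bond is C3–C1' of the isoflavone. Both carbons are innately nucleophilic, so C3 is inverted into an enolonium equivalent, a chromon-3-yl(mesityl)iodonium salt. It is joined by copper-catalysed C–H coupling to silyl-capped resorcinol, with no halide, boron or lasting protecting group on ring B.
3. Iodonium salt ⇒ ortho-hydroxyaryl enaminone ⇒ 2',6'-dihydroxy-4'-methoxyacetophenone + DMF dimethyl acetal.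
4. Allyl alcohol ⇒ chalcone ⇒ 4'-hydroxyacetophenone + 2,4-dimethoxybenzaldehyde.
5. Ring order: only the pyranone ring C is built (step 2). The four benzene rings are bought.

The facial sense of the phosphoric acid in step 6 cannot be derived with certainty, so the enantiomer of the acid that leads to the (R)-product is to be established on the first run.

**Step 1**
Reactants: 1 1-(2,6-dihydroxy-4-methoxyphenyl)ethan-1-one; 2 N,N-dimethylformamide dimethyl acetal
Product: 3 (E)-1-(2,6-dihydroxy-4-methoxyphenyl)-3-(dimethylamino)prop-2-en-1-one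
Conditions: 2 (1.5 equiv), toluene, 80 °C, 3 h
Reagents that add atoms: none
Why: Enaminone condensation (aminomethylenation with an amide acetal): the acidic acetyl CH3 of the chelated aryl ketone condenses with 2, losing two MeOH, to give the E-enaminone that carries the future C2.

**Step 2**
Reactants: 3 (E)-1-(2,6-dihydroxy-4-methoxyphenyl)-3-(dimethylamino)prop-2-en-1-one
Product: 4 (5-hydroxy-7-methoxy-4-oxo-4H-chromen-3-yl)(2,4,6-trimethylphenyl)iodonium trifluoromethanesulfonate
Conditions: MesI(OAc)2 (1.05 equiv), TfOH (1.05 equiv), CH2Cl2, premix at −40 °C, add 3, −40 °C to rt; precipitate with Et2O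
Reagents that add atoms: iodomesitylene diacetate, CC(=O)OI(OC(C)=O)c1c(C)cc(C)cc1C; trifluoromethanesulfonic acid, OS(=O)(=O)C(F)(F)F
Why: Proposed new method: the TfOH-activated λ3-iodane is attacked by the strongly nucleophilic enaminone α-carbon, and the ortho-OH then adds to the iminium carbon and expels Me2NH, which closes ring C and turns the normally nucleophilic C3 into an enolonium equivalent; this electrophile-triggered chromone annulation is known for I2 and for sulfenyl or selenenyl halides, and the closest known reaction type is the direct formation of alkenyl(aryl)iodonium salts from enaminone-type C–H bonds such as uracil C5 with ArI(OAc)2/TfOH.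

**Step 3 (key step)**
Reactants: 4 (5-hydroxy-7-methoxy-4-oxo-4H-chromen-3-yl)(2,4,6-trimethylphenyl)iodonium trifluoromethanesulfonate; 5 1,3-bis(trimethylsilyloxy)benzene
Product: 7 cajanin = 3-(2,4-dihydroxyphenyl)-5-hydroxy-7-methoxy-4H-chromen-4-one, via cajanin 2',4'-bis(trimethylsilyl) ether 6 (not isolated)
Conditions: 5 (3 equiv), Cu(OTf)2 (10 mol %), 2,6-di-tert-butylpyridine (1.2 equiv), ClCH2CH2Cl, 50 °C; then 1 M HCl, THF, rt
Reagents that add atoms: none
Why: Proposed new method: monovalent copper formed in situ takes the less hindered chromon-3-yl group from iodine (mesityl leaves as MesI) to give a strongly electrophilic chromon-3-yl trivalent-copper triflate, an α-keto cation (enolonium) equivalent, which is attacked by the most nucleophilic carbon of 5 (C4, para to one OSiMe3 and ortho to the other) in a Friedel–Crafts-type C–H arylation with reductive elimination, so that two innately nucleophilic carbons are joined; the closest known reaction types are the Cu(OTf)2-catalysed para-selective C–H arylation of anisole-type ethers with diaryliodonium triflates and copper-catalysed alkenyl transfer from alkenyl(aryl)iodonium salts, and the silyl caps block O-alkenylation and fall off in the acid work-up.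

**Step 4**
Reactants: 8 4'-hydroxyacetophenone; 9 2,4-dimethoxybenzaldehyde
Product: 10 (E)-3-(2,4-dimethoxyphenyl)-1-(4-hydroxyphenyl)prop-2-en-1-one
Conditions: KOH (50% aq, 5 equiv), EtOH, rt, 24 h; then HCl to pH 5
Reagents that add atoms: none
Why: Claisen–Schmidt aldol condensation of a methyl ketone with a non-enolisable aldehyde, in which E1cB dehydration gives only the E-chalcone.

**Step 5**
Reactants: 10 (E)-3-(2,4-dimethoxyphenyl)-1-(4-hydroxyphenyl)prop-2-en-1-one
Product: 11 (±)-(E)-3-(2,4-dimethoxyphenyl)-1-(4-hydroxyphenyl)prop-2-en-1-ol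
Conditions: i-Bu2AlH (3.5 equiv), THF/toluene, −78 to 0 °C; aq KNaC4H4O6 work-up at pH ≥ 7; used at once
Reagents that add atoms: none
Why: Selective 1,2-reduction of an enone with i-Bu2AlH, which first caps the free phenol as a weakly donating aluminium phenoxide (as in the reduction of unprotected hydroxycinnamates) and then delivers hydride to C=O; the carbinol centre is racemic on purpose because it is erased in step 6.

**Step 6**
Reactants: 7 cajanin; 11 (±)-(E)-3-(2,4-dimethoxyphenyl)-1-(4-hydroxyphenyl)prop-2-en-1-ol
Product: 13 caraganin A = 3-{5-[(1R,2E)-1-(2,4-dimethoxyphenyl)-3-(4-hydroxyphenyl)prop-2-en-1-yl]-2,4-dihydroxyphenyl}-5-hydroxy-7-methoxy-4H-chromen-4-one, via vinylogous para-quinone methide 12 (not isolated)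
Conditions: 3,3'-bis(2,4,6-triisopropylphenyl)-1,1'-binaphthyl-2,2'-diyl hydrogen phosphate (10 mol %, whichever enantiomer gives (R)-13), 5 Å MS, CH2Cl2/MeCN 4:1, −30 °C, slow addition of 11 (1.2 equiv)
Reagents that add atoms: none
Why: Proposed new method: the acid dehydrates 11 to 12, which stays hydrogen-bonded or ion-paired to the chiral phosphate, and the free resorcinol carbon C5' of 7 (ortho to the 4'-OH that binds the phosphoryl oxygen, and more nucleophilic than the carbonyl-deactivated ring A or the crowded C3') adds to the remote terminus bearing the dimethoxyphenyl group in an asymmetric Friedel–Crafts 1,8-addition, which restores the phenol, leaves the E-styrene and sets the R centre because the triisopropylphenyl walls shield one face; the closest known reaction types are phosphoric-acid-catalysed 1,6-additions of naphthols and phenols to para-quinone methides made in situ, 1,8-additions to alkynyl para-quinone methides, and chiral ion-pair substitution of 1,3-diarylallyl alcohols.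

**Compound list**
1 | 1-(2,6-dihydroxy-4-methoxyphenyl)ethan-1-one | COc1cc(O)c(C(C)=O)c(O)c1 | starting material
2 | N,N-dimethylformamide dimethyl acetal | COC(OC)N(C)C | starting material
3 | (E)-1-(2,6-dihydroxy-4-methoxyphenyl)-3-(dimethylamino)prop-2-en-1-one | COc1cc(O)c(C(=O)/C=C/N(C)C)c(O)c1 | intermediate
4 | (5-hydroxy-7-methoxy-4-oxo-4H-chromen-3-yl)(2,4,6-trimethylphenyl)iodonium trifluoromethanesulfonate | COc1cc(O)c2c(=O)c([I+]c3c(C)cc(C)cc3C)coc2c1.[O-]S(=O)(=O)C(F)(F)F | intermediate
5 | 1,3-bis(trimethylsilyloxy)benzene | C[Si](C)(C)Oc1cccc(O[Si](C)(C)C)c1 | starting material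
6 | 3-[2,4-bis(trimethylsilyloxy)phenyl]-5-hydroxy-7-methoxy-4H-chromen-4-one | COc1cc(O)c2c(=O)c(-c3ccc(O[Si](C)(C)C)cc3O[Si](C)(C)C)coc2c1 | intermediate
7 | cajanin, 3-(2,4-dihydroxyphenyl)-5-hydroxy-7-methoxy-4H-chromen-4-one | COc1cc(O)c2c(=O)c(-c3ccc(O)cc3O)coc2c1 | intermediate
8 | 4'-hydroxyacetophenone | CC(=O)c1ccc(O)cc1 | starting material
9 | 2,4-dimethoxybenzaldehyde | COc1ccc(C=O)c(OC)c1 | starting material
10 | (E)-3-(2,4-dimethoxyphenyl)-1-(4-hydroxyphenyl)prop-2-en-1-one | COc1ccc(/C=C/C(=O)c2ccc(O)cc2)c(OC)c1 | intermediate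
11 | (±)-(E)-3-(2,4-dimethoxyphenyl)-1-(4-hydroxyphenyl)prop-2-en-1-ol (racemic carbinol) | COc1ccc(/C=C/C(O)c2ccc(O)cc2)c(OC)c1 | intermediate
12 | 4-[(2E)-3-(2,4-dimethoxyphenyl)prop-2-en-1-ylidene]cyclohexa-2,5-dien-1-one | COc1ccc(/C=C/C=C2C=CC(=O)C=C2)c(OC)c1 | intermediate
13 | caraganin A, (R) at the triaryl-type methine, E alkene | COc1ccc([C@H](/C=C/c2ccc(O)cc2)c2cc(-c3coc4cc(OC)cc(O)c4c3=O)c(O)cc2O)c(OC)c1 | target

**Total step count:** 6. **Longest linear sequence:** 4 (steps 1, 2, 3, 6).

**Steps most likely to fail**

**Step 3 (key coupling).**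
- Risks:
  - Copper may be tied up by the 5-OH/4-C=O chelate.
  - Mesityl may be transferred instead of the chromonyl group.
  - The product may be arylated a second time.
  - The arene may attack C2 instead of C3.
- Fallback: this sets out from 3 and comes back at 7, and moves the reversed polarity from the chromone to ring B.
  - 1,3-Bis(benzyloxy)benzene is treated with MesI(OAc)2/TfOH to give [2,4-bis(benzyloxy)phenyl](2,4,6-trimethylphenyl)iodonium trifluoromethanesulfonate F1, an aryl cation equivalent.
  - Cu(OTf)2-catalysed transfer of this aryl group to the nucleophilic α-carbon of enaminone 3 is followed by spontaneous ring closure with loss of dimethylamine. This gives 3-[2,4-bis(benzyloxy)phenyl]-5-hydroxy-7-methoxy-4H-chromen-4-one F2.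
  - Hydrogenolysis (H2, palladium on carbon, EtOAc) gives 7.

**Step 6 (stereocentre).**
- Risks:
  - 1,6-Addition may occur at the other allyl terminus.
  - Alkylation may occur at C3', C6 or C8.
  - The ee may be modest, because the new centre lies far from the bound oxygen.
  - Alcohol 11 may self-condense.
- Fallback: this sets out from 7 (together with 9) and comes back at 13. It makes the alkene the nucleophile and ring B the quinone methide.
  - The magnesium phenolate of 7 (EtMgBr, toluene) undergoes ortho-directed hydroxyalkylation with 9. This gives 3-{5-[(2,4-dimethoxyphenyl)(hydroxy)methyl]-2,4-dihydroxyphenyl}-5-hydroxy-7-methoxy-4H-chromen-4-one F3.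
  - Its ortho-quinone methide is then trapped by (E)-[2-(4-hydroxyphenyl)ethenyl]boronic acid F4, made from 4-ethynylphenol with catecholborane and then water.
  - The trapping is run under (R)-3,3'-dibromo-1,1'-bi-2-naphthol catalysis, an asymmetric boronate addition in which regiochemistry is no longer in question. It gives 13.

**Step 2 (iodonium salt).**
- Risks:
  - The activated trivalent-iodine reagent may oxidise the ring A phenols.
  - The enaminone may close under acid to the plain chromone before C–I bond formation.
- Fallback: this sets out from 3 and comes back at 4, and forms the C–I bond first at the monovalent-iodine level.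
  - I2 in CHCl3 converts 3 into 5-hydroxy-3-iodo-7-methoxy-4H-chromen-4-one F5, a well-known iodocyclisation.
  - F5 is then oxidised in the presence of mesitylene (mCPBA, TfOH, CH2Cl2, 0 °C). The arene attacks the resulting λ3-iodane to give 4.

**Further compounds**
F1 | step 3 | [2,4-bis(benzyloxy)phenyl](2,4,6-trimethylphenyl)iodonium trifluoromethanesulfonate | Cc1cc(C)c([I+]c2ccc(OCc3ccccc3)cc2OCc2ccccc2)c(C)c1.[O-]S(=O)(=O)C(F)(F)F
F2 | step 3 | 3-[2,4-bis(benzyloxy)phenyl]-5-hydroxy-7-methoxy-4H-chromen-4-one | COc1cc(O)c2c(=O)c(-c3ccc(OCc4ccccc4)cc3OCc3ccccc3)coc2c1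
F3 | step 6 | 3-{5-[(2,4-dimethoxyphenyl)(hydroxy)methyl]-2,4-dihydroxyphenyl}-5-hydroxy-7-methoxy-4H-chromen-4-one (racemic) | COc1ccc(C(O)c2cc(-c3coc4cc(OC)cc(O)c4c3=O)c(O)cc2O)c(OC)c1
F4 | step 6 | (E)-[2-(4-hydroxyphenyl)ethenyl]boronic acid | OB(O)/C=C/c1ccc(O)cc1
F5 | step 2 | 5-hydroxy-3-iodo-7-methoxy-4H-chromen-4-one | COc1cc(O)c2c(=O)c(I)coc2c1
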